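## Retrosynthetic overview
- Prismatomerin comes from Heck arylation of the exocyclic α-methylene lactone **14**. That lactone comes from aldol/elimination of the lactone CH2 in **12**. The ring alkene C6=C7 comes from a C6 alcohol by E2.
- Key disconnection: a SmI2 ketyl–olefin cyclization/lactonization of cyclopentanone **8**, which carries a β-alkoxyacrylate on the acetal oxygen. It forms C8–C10, the THF acetal ring and the spiro quaternary carbinol lactone in one operation.
- Precursor **8** comes from lactol **6** plus methyl propiolate. **6** comes from a formal [3+3] Michael/lactolization of formylenone **4** with methyl formylacetate. **4** comes from (R)-4-OTBS-cyclopentenone, whose C6 stereocentre relays C5.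
- Ring order: cyclopentane (starting material), then dihydropyran lactol (Step 3), then THF plus γ-lactone (Step 5, radical), then cyclopentene alkene, then arylidene.

Assumptions (C numbers follow iridoid numbering: C1 acetal, C3–C4 enol ether, C5/C9 ring fusion, C8 quaternary carbon, C10 the THF carbon, Cg/Ch the lactone α-carbon/carbonyl):
- TBS is a protecting group.
- Sodium methyl formylacetate is commercial, or made from methyl acetate and methyl formate.
- The two anomers of lactol **6** and of acrylate **8** interconvert through reversible oxa-Michael/hemiacetal exchange. Only the anomer whose C1 acrylate oxygen is cis to C8 across the pyran ring cyclizes.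

---

## Route

**Step 1**
Reactants: **1** (R)-4-(TBSO)cyclopent-2-en-1-one; **2** formaldehyde
Product: **3** (R)-4-(TBSO)-2-(hydroxymethyl)cyclopent-2-en-1-one
Conditions: 37% aq. HCHO, imidazole, THF/H2O, rt
Reagents that add atoms: none (all atoms come from 1 and 2)
Why: Morita–Baylis–Hillman hydroxymethylation at the enone α-carbon (future C9). No stereocentre is formed, and the C6–OTBS centre is untouched.

**Step 2**
Reactants: **3**
Product: **4** (R)-4-(TBSO)-2-formylcyclopent-2-en-1-one
Conditions: Dess–Martin periodinane, NaHCO3, CH2Cl2, 0 °C; use crude at once
Reagents that add atoms: none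
Why: Dess–Martin oxidation of the allylic primary alcohol. The product is a doubly activated alkylidene-1,3-dicarbonyl that polymerizes on standing, so it is telescoped.

**Step 3**
Reactants: **4**; **5** sodium methyl formylacetate
Product: **6** cis-fused iridoid-type lactol: methyl 1-hydroxy-5-(TBSO)-7-oxo-1,4a,5,6,7,7a-hexahydrocyclopenta[c]pyran-4-carboxylate. C4a-H and C7a-H are cis; the C4a ring bond (C4) is trans to OTBS; C1 is the anomer with the hydroxyl cis to the C7 ketone across the pyran.
Conditions: **5** (1.2 equiv), THF, 0 °C to rt; then AcOH, CH2Cl2, rt
Reagents that add atoms: none (all atoms come from 4 and 5)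
Why: The formylacetate carbon adds to C5, the β-carbon of the doubly activated alkene, anti to the C6 OTBS; this sets C5. The C9 enol protonates and epimerizes to the cis-fused arrangement, and the formylacetate enol OH closes onto the C1 aldehyde to give the lactol. Proposed new method: formal [3+3] Michael/hemiacetalization annulation; the closest known chemistry is Tietze-type Knoevenagel/Michael–lactolization of 1,3-dicarbonyls and the ring closure of iridoid aglycone dialdehydes to lactols.

**Step 4**
Reactants: **6**; **7** methyl propiolate
Product: **8** (E)-β-alkoxyacrylate of the lactol (methyl (E)-3-[(1-pyranyl)oxy]acrylate on the C1 oxygen), with the C8 ketone and the C6 OTBS retained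
Conditions: **7** (1.5 equiv), N-methylmorpholine (10 mol%), CH2Cl2, rt
Reagents that add atoms: none (all atoms come from 6 and 7)
Why: Nucleophile-catalyzed oxa-Michael addition of the anomeric OH to the propiolate gives the E-enol ether. The reaction is reversible, so the anomers equilibrate and the productive one is drawn off.

**Step 5** (key radical step)
Reactants: **8**
Product: **9** tetracycle: pyran, THF acetal, spiro γ-lactone (Cg-H2) and the cyclopentane carrying C6-OTBS
Conditions: SmI2 (2.5 equiv), HMPA (10 equiv), t-BuOH (2 equiv), THF, −78 °C to rt
Reagents that add atoms: none (MeOH is lost in lactonization)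
Why: SmI2 reduces the C8 ketone to a Sm(III) ketyl. It adds 5-exo to C10, the β-carbon of the alkoxyacrylate, on the face bearing the C1–O tether. This forms the C8 quaternary centre (C10 up, O down) and the THF ring. The α-ester radical is reduced to a Sm enolate and protonated by t-BuOH. The α-face Sm alkoxide then attacks the acrylate ester to give the cis-fused γ-lactone (the ring fusion fixes C10). Proposed new method: ketyl–β-alkoxyacrylate cyclization/lactonization in a substrate that also contains a push–pull dihydropyran. The closest known reactions are Molander ketyl–olefin cyclization/lactonization of keto-acrylates and ketyl additions to β-alkoxyacrylates.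

**Step 6**
Reactants: **9**
Product: **10** C6 alcohol (α-OH)
Conditions: HF·pyridine, pyridine, THF, 0 °C to rt
Reagents that add atoms: none
Why: Buffered fluoride removes the TBS; the lactone, acetal and enol ether-ester survive.

**Step 7**
Reactants: **10**
Product: **11** C6 α-mesylate
Conditions: MsCl, Et3N, CH2Cl2, 0 °C
Reagents that add atoms: methanesulfonyl chloride, CS(=O)(=O)Cl
Why: Standard sulfonylation with retention at C6.

**Step 8**
Reactants: **11**
Product: **12** alkene C6=C7 (deoxy-arylidene "dihydro" lactone, Cg-H2)
Conditions: DBU, toluene, 90 °C
Reagents that add atoms: none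
Why: E2 elimination. The mesylate is α and H5 is also α (syn), so only H7β is anti-periplanar. This gives C6=C7 regiospecifically, and C5 keeps its configuration.

**Step 9**
Reactants: **12**; **2** formaldehyde
Product: **13** α-hydroxymethyl lactone (Cg epimers)
Conditions: LiHMDS, THF, −78 °C; then monomeric CH2O (from paraformaldehyde), −78 °C
Reagents that add atoms: none (formaldehyde is compound 2)
Why: Lactone enolate aldol. It is trapped at −78 °C before β-alkoxide E1cB can occur. The Cg stereocentre is destroyed in Step 10.

**Step 10**
Reactants: **13**
Product: **14** α-methylene lactone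
Conditions: MsCl, Et3N, CH2Cl2, 0 °C to rt; then DBU
Reagents that add atoms: none (the mesylate is lost)
Why: Mesylation and E1cB elimination of the β-hydroxy lactone.

**Step 11**
Reactants: **14**; **15** 4-iodophenol
Product: **16** prismatomerin
Conditions: Pd(OAc)2 (5 mol%), P(o-tol)3, Et3N, MeCN, 80 °C
Reagents that add atoms: none (4-iodophenol is compound 15)
Why: Heck arylation of the 1,1-disubstituted electron-poor alkene. β-Hydride elimination gives the thermodynamic (E)-arylidene, with aryl trans to C=O and cis to C10, as in the target.

---

## Compound list
1 | (R)-4-(TBSO)cyclopent-2-en-1-one | `O=C1C=C[C@H](O[Si](C)(C)C(C)(C)C)C1` | starting material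
2 | formaldehyde | `C=O` | starting material
3 | MBH adduct | `OCC1=C[C@H](O[Si](C)(C)C(C)(C)C)CC1=O` | intermediate
4 | 2-formyl enone | `O=CC1=C[C@H](O[Si](C)(C)C(C)(C)C)CC1=O` | intermediate
5 | sodium methyl formylacetate | `COC(=O)C=C[O-].[Na+]` | starting material
6 | lactol | `COC(=O)C1=CO[C@H](O)[C@@H]2C(=O)C[C@@H](O[Si](C)(C)C(C)(C)C)[C@H]12` | intermediate
7 | methyl propiolate | `C#CC(=O)OC` | starting material
8 | E-acrylate ketone | `COC(=O)C1=CO[C@H](O/C=C/C(=O)OC)[C@@H]2C(=O)C[C@@H](O[Si](C)(C)C(C)(C)C)[C@H]12` | intermediate
9 | tetracyclic lactone (C6-OTBS) | `COC(=O)C1=CO[C@@H]2O[C@H]3CC(=O)O[C@]34C[C@@H](O[Si](C)(C)C(C)(C)C)[C@H]1[C@H]24` | intermediate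
10 | C6 alcohol | `COC(=O)C1=CO[C@@H]2O[C@H]3CC(=O)O[C@]34C[C@@H](O)[C@H]1[C@H]24` | intermediate
11 | C6 mesylate | `COC(=O)C1=CO[C@@H]2O[C@H]3CC(=O)O[C@]34C[C@@H](OS(C)(=O)=O)[C@H]1[C@H]24` | intermediate
12 | C6=C7 alkene lactone | `COC(=O)C1=CO[C@@H]2O[C@H]3CC(=O)O[C@]34C=C[C@H]1[C@H]24` | intermediate
13 | α-hydroxymethyl lactone | `COC(=O)C1=CO[C@@H]2O[C@H]3C(CO)C(=O)O[C@]34C=C[C@H]1[C@H]24` | intermediate
14 | α-methylene lactone | `COC(=O)C1=CO[C@@H]2O[C@H]3C(=C)C(=O)O[C@]34C=C[C@H]1[C@H]24` | intermediate
15 | 4-iodophenol | `Oc1ccc(I)cc1` | starting material
16 | prismatomerin | `COC(=O)C1=CO[C@@H]2O[C@H]3/C(=C\c4ccc(O)cc4)C(=O)O[C@]34C=C[C@H]1[C@H]24` | target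

---

**Total steps:** 11
**Longest linear sequence:** 11

**Three steps most likely to fail**
1. **Step 5 (SmI2 cascade).** Risks are over-reduction of the vinylogous carbonate, E1cB loss of the THF oxygen from the Sm enolate, and use of the wrong C1 anomer.
   Fallback (different approach): add a (Z)-3-iodoacrylate-derived organochromium (NHK) to the C8 ketone of the lactol. Spontaneous lactonization gives the spiro butenolide. Then close the THF by oxa-Michael addition of the C1 hydroxyl onto the butenolide β-carbon.
2. **Step 3 (formal [3+3]).** The product may stay as the open 2-formylketone enol instead of the ring-closed lactol.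
   Fallback: build the pyran by 6-endo vinyl-radical cyclization of an α-iodo-β-alkoxyacrylate onto a 2-(dimethoxymethyl)cyclopentenone, which forms the C4–C5 bond.
3. **Step 9 (lactone α-hydroxymethylation).** The β-alkoxy lactone enolate can undergo E1cB ring opening.
   Fallback: skip the lactone enolate and form the arylidene by a mild Lewis-acid (TiCl4/Et3N) aldol condensation of **12** with protected 4-hydroxybenzaldehyde. This replaces Steps 9–11 with one condensation and deprotection.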